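**Retrosynthetic overview**

1. Target ⇐ C7 oxidation, C16–Se reduction and O19 desilylation of a 16-selanyl spiro-ether, which comes from a furan-dearomatising cascade on a 7β-acetoxy-8α,9α-epoxy furanolabdane (forms O9–C13 and C8–OAc together).
2. That epoxide ⇐ 8-en-7-one ⇐ oxidative 1,3-transposition of the adduct of a 9-oxo-7-ene decalin and 2-(furan-3-yl)ethyllithium (from 3-bromofuran).
3. The decalin ⇐ dehydration/hydrogenation of a bicyclic aldol ⇐ key step: enantioselective, symmetry-breaking copper hydride reductive aldol of an achiral dione-enoate (C4–C5 bond; sets C4 and C10).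
4. Ring order: ring B (bought as 2-methylcyclohexane-1,3-dione) → ring A (step 3) → furan appended (step 10) → ring C (spiro tetrahydrofuran) closed while the furan is dearomatised to ring D (step 15).

Assumption: labdane numbering with α/β = below/above the decalin as usually drawn is used throughout, and in step 3 the ligand enantiomer is taken to be the one that delivers the product shown.

**Step 1**
Reactants: 1 2-methylcyclohexane-1,3-dione; 2 acrolein (prop-2-enal)
Product: 3 3-(1-methyl-2,6-dioxocyclohexyl)propanal
Conditions: H2O, rt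
Reagents that add atoms: none
Why: Michael addition of the acidic cyclic 1,3-dione to acrolein gives the 2,2-disubstituted dione, which is achiral (mirror plane), so no stereocentre is formed.

**Step 2**
Reactants: 3 3-(1-methyl-2,6-dioxocyclohexyl)propanal; 4 ethyl 2-(triphenyl-λ5-phosphanylidene)propanoate
Product: 5 ethyl (2E)-2-methyl-5-(1-methyl-2,6-dioxocyclohexyl)pent-2-enoate
Conditions: CH2Cl2, rt
Reagents that add atoms: none
Why: Wittig olefination with a stabilised ylide is selective for the aldehyde over the hindered ring ketones and gives the (E)-trisubstituted enoate; the product keeps the mirror plane.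

**Step 3**
Reactants: 5 ethyl (2E)-2-methyl-5-(1-methyl-2,6-dioxocyclohexyl)pent-2-enoate
Product: 7 ethyl 5β-hydroxy-4α,10β-dimethyl-9-oxodecalin-4β-carboxylate (cis-fused; OH/ester/C10-methyl all β), via silyl ether 6 (not isolated)
Conditions: Cu(OAc)2·H2O (5 mol %), DTBM-SEGPHOS (5.5 mol %, enantiomer chosen to give the 10S configuration), PhMe2SiH (1.5 equiv), toluene, −20 °C to rt; then 1 M HCl, THF
Reagents that add atoms: none
Why: Proposed new method: monovalent copper hydride adds hydride to C3 of the enoate and the tetrasubstituted copper enolate attacks one of the two enantiotopic ring ketones through a closed chair (Zimmerman–Traxler) transition state in which copper bridges enolate and ketone oxygen, so the ester, the new C5 hydroxyl and the C10 methyl end up cis (C4, C5 and C10 set together, the chiral bisphosphine choosing the carbonyl), and silyl transfer to the aldolate makes ring closure irreversible; the closest known reaction is the copper hydride domino conjugate reduction–aldol (reductive aldol) desymmetrisation of enoate-tethered 2-methylcycloalkane-1,3-diones, extended here to an α-methyl enoate that creates the C4 quaternary centre.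

**Step 4**
Reactants: 7 ethyl 5β-hydroxy-4α,10β-dimethyl-9-oxodecalin-4β-carboxylate
Product: 8 ethyl 4α,10β-dimethyl-9-oxodecal-5-ene-4β-carboxylate
Conditions: Burgess reagent, toluene, 70 °C
Reagents that add atoms: none
Why: Burgess dehydration (syn-elimination) of the tertiary alcohol can only go towards C6 because C4 and C10 are quaternary, and the neutral conditions avoid retro-aldol cleavage and cationic methyl shifts; C5 is deliberately erased while C4 and C10 stay.

**Step 5**
Reactants: 8 ethyl 4α,10β-dimethyl-9-oxodecal-5-ene-4β-carboxylate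
Product: 9 ethyl 4α,10β-dimethyl-9-oxo-5α-decalin-4β-carboxylate (trans-fused)
Conditions: H2 (4 atm), Pd/C, EtOAc/AcOH, rt
Reagents that add atoms: none
Why: heterogeneous catalytic hydrogenation delivers hydrogen to the α-face because the β-face of C5=C6 is screened by the axial C10 methyl and the axial C4 ester, giving the trans-decalin (5α-H).

**Step 6**
Reactants: 9 ethyl 4α,10β-dimethyl-9-oxo-5α-decalin-4β-carboxylate
Product: 10 ethyl 4α,8,10β-trimethyl-9-oxo-5α-decalin-4β-carboxylate (C8 epimers)
Conditions: LDA, THF, −78 °C; MeI, −78 to 0 °C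
Reagents that add atoms: iodomethane, CI
Why: enolate alkylation is regiospecific because C8 is the only enolisable position (C10 and C4 are quaternary); the C8 configuration is irrelevant since it is removed in step 7.

**Step 7**
Reactants: 10 ethyl 4α,8,10β-trimethyl-9-oxo-5α-decalin-4β-carboxylate
Product: 11 ethyl 4α,8,10β-trimethyl-9-oxo-5α-decal-7-ene-4β-carboxylate
Conditions: IBX, toluene/DMSO (2:1), 70 °C
Reagents that add atoms: none
Why: IBX dehydrogenation of the ketone can only introduce the C7=C8 double bond and gives the 2,6,6-trisubstituted cyclohexenone needed for 1,2-addition and transposition.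

**Step 8**
Reactants: 12 3-bromofuran; 13 oxirane
Product: 15 2-(furan-3-yl)ethan-1-ol, via furan-3-yllithium 14 (not isolated)
Conditions: n-BuLi, THF, −78 °C; then 13, BF3·OEt2, −78 °C; H2O
Reagents that add atoms: none
Why: bromine–lithium exchange at −78 °C gives 3-lithiofuran without migration to C2, and it opens the BF3-activated epoxide (organolithium epoxide opening).

**Step 9**
Reactants: 15 2-(furan-3-yl)ethan-1-ol
Product: 16 3-(2-iodoethyl)furan
Conditions: I2, PPh3, imidazole, CH2Cl2, 0 °C
Reagents that add atoms: iodine, II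
Why: Appel-type iodination of the primary alcohol runs under neutral conditions that the acid-sensitive furan tolerates.

**Step 10**
Reactants: 11 ethyl 4α,8,10β-trimethyl-9-oxo-5α-decal-7-ene-4β-carboxylate; 16 3-(2-iodoethyl)furan
Product: 18 ethyl 15,16-epoxy-9-hydroxylabda-7,13(16),14-trien-19-oate (C9 epimers), via [2-(furan-3-yl)ethyl]lithium 17 (not isolated)
Conditions: 16, t-BuLi (2 equiv), Et2O, −78 °C; then 11, THF, −78 to −20 °C; H2O
Reagents that add atoms: none
Why: iodine–lithium exchange followed by 1,2-addition of the primary alkyllithium to the enone carbonyl (the neopentyl-type ester is far slower); the C9 configuration does not matter because C9 becomes sp2 in step 11.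

**Step 11**
Reactants: 18 ethyl 15,16-epoxy-9-hydroxylabda-7,13(16),14-trien-19-oate
Product: 19 ethyl 15,16-epoxy-7-oxolabda-8,13(16),14-trien-19-oate
Conditions: IBX, DMSO, 55 °C
Reagents that add atoms: none
Why: oxidative 1,3-transposition of the tertiary allylic alcohol (Babler–Dauben type, run with IBX so the furan is left alone) moves the oxygen from C9 to C7 and gives the tetrasubstituted 8-en-7-one.

**Step 12**
Reactants: 19 ethyl 15,16-epoxy-7-oxolabda-8,13(16),14-trien-19-oate
Product: 20 15,16-epoxylabda-8,13(16),14-triene-7β,19-diol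
Conditions: LiAlH4, THF, 0 to 50 °C
Reagents that add atoms: none
Why: LiAlH4 reduces the ester to the C19 primary alcohol and the enone 1,2 to the allylic alcohol; the small hydride attacks C7 axially from the α-face (only H-5α in the way) and gives the equatorial 7β-alcohol.

**Step 13**
Reactants: 20 15,16-epoxylabda-8,13(16),14-triene-7β,19-diol
Product: 22 7β-acetoxy-19-(tert-butyldimethylsilyloxy)-15,16-epoxylabda-8,13(16),14-triene, via 19-silyl ether 21 (not isolated)
Conditions: TBSCl (1.05 equiv), imidazole, CH2Cl2, 0 °C; then Ac2O, Et3N, DMAP (cat.), rt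
Reagents that add atoms: tert-butyl(chloro)dimethylsilane, CC(C)(C)[Si](C)(C)Cl; acetic anhydride, CC(=O)OC(C)=O
Why: the primary alcohol is silylated much faster than the hindered secondary allylic alcohol, which is then acetylated in the same flask (selective silylation, then DMAP-catalysed acylation); no stereocentre changes.

**Step 14**
Reactants: 22 7β-acetoxy-19-(tert-butyldimethylsilyloxy)-15,16-epoxylabda-8,13(16),14-triene
Product: 23 7β-acetoxy-19-(tert-butyldimethylsilyloxy)-8α,9α:15,16-diepoxylabda-13(16),14-diene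
Conditions: mCPBA (1.1 equiv), NaHCO3, CH2Cl2, −20 to 0 °C
Reagents that add atoms: 3-chloroperoxybenzoic acid, OOC(=O)c1cccc(Cl)c1
Why: Prilezhaev epoxidation; the tetrasubstituted alkene is far more nucleophilic than the 3-alkylfuran, and the peracid comes from the α-face, anti to the axial C10 methyl and to the 7β-acetate, which sets 8α,9α.

**Step 15**
Reactants: 23 7β-acetoxy-19-(tert-butyldimethylsilyloxy)-8α,9α:15,16-diepoxylabda-13(16),14-diene
Product: 25 8β-acetoxy-19-(tert-butyldimethylsilyloxy)-9α,13R:15,16-diepoxy-16-(phenylselanyl)labd-14-en-7β-ol (C16 epimers), via acetoxonium triflate 24 (not isolated)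
Conditions: PhSeCl (1.0 equiv), AgOTf, 4 Å MS, CH2Cl2, −78 °C; then sat. aq. NaHCO3, −78 to 0 °C
Reagents that add atoms: benzeneselenenyl chloride, Cl[Se]c1ccccc1; water, O
Why: Proposed new method: PhSeOTf attacks the furan at C16 (the α-position next to the alkyl group, as in electrophilic substitution of 3-alkylfurans), the cation is captured at C13 by the epoxide oxygen (five-membered ring), the epoxonium ion is opened at C8 from the β-face by the trans 7β-acetate to give acetoxonium ion 24, and water cleaves this to the axial 8β-acetate and equatorial 7β-alcohol, so that C9 keeps its α-oxygen, C8 is inverted to 8β-OAc and C13 is set with the CH(SePh) carbon turned towards C8 (13R expected, selectivity possibly modest, epimer separable here); the closest known reactions are halonium- or selenonium-triggered epoxide-opening cascades ended by an ester or carbonate carbonyl, acyloxonium-assisted trans-diaxial opening of epoxy acetates, and the proton-mediated 9-OH/furan spiro-etherification that links furanic and prefuranic labdanes.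

**Step 16**
Reactants: 25 8β-acetoxy-19-(tert-butyldimethylsilyloxy)-9α,13R:15,16-diepoxy-16-(phenylselanyl)labd-14-en-7β-ol
Product: 26 8β-acetoxy-19-(tert-butyldimethylsilyloxy)-9α,13R:15,16-diepoxylabd-14-en-7β-ol
Conditions: Bu3SnH, AIBN (cat.), toluene, 80 °C
Reagents that add atoms: none
Why: radical chain reduction of the O,Se-acetal carbon (C–Se homolysis, α-oxy radical, hydrogen transfer from the tin hydride) turns C16 into CH2 under neutral conditions that leave the enol ether, the acetate and all stereocentres untouched.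

**Step 17**
Reactants: 26 8β-acetoxy-19-(tert-butyldimethylsilyloxy)-9α,13R:15,16-diepoxylabd-14-en-7β-ol
Product: 27 8β-acetoxy-19-(tert-butyldimethylsilyloxy)-9α,13R:15,16-diepoxylabd-14-en-7-one
Conditions: DMP, NaHCO3, CH2Cl2, 0 °C to rt
Reagents that add atoms: none
Why: Dess–Martin oxidation of the secondary alcohol under buffered conditions gives the C7 ketone without opening the acid-labile spiro enol ether and removes the chance of acetyl migration from O8 to O7.

**Step 18**
Reactants: 27 8β-acetoxy-19-(tert-butyldimethylsilyloxy)-9α,13R:15,16-diepoxylabd-14-en-7-one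
Product: 28 8β-acetoxy-9α,13R:15,16-diepoxy-19-hydroxylabd-14-en-7-one (target CNP0239339.1)
Conditions: TBAF, AcOH, THF, rt
Reagents that add atoms: none
Why: buffered fluoride desilylation frees the primary alcohol; the tertiary acetate has no neighbouring OH to migrate to, C8 has no α-H so the β-alkoxy ketone cannot open by retro-oxa-Michael reaction, and the enol ether is stable to fluoride.

**Compound list**

1 | 2-methylcyclohexane-1,3-dione | CC1C(=O)CCCC1=O | starting material
2 | acrolein | C=CC=O | starting material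
3 | 3-(1-methyl-2,6-dioxocyclohexyl)propanal | CC1(CCC=O)C(=O)CCCC1=O | intermediate
4 | ethyl 2-(triphenyl-λ5-phosphanylidene)propanoate | CCOC(=O)C(C)=P(c1ccccc1)(c1ccccc1)c1ccccc1 | starting material
5 | ethyl (2E)-2-methyl-5-(1-methyl-2,6-dioxocyclohexyl)pent-2-enoate | CCOC(=O)/C(C)=C/CCC1(C)C(=O)CCCC1=O | intermediate
6 | O5-dimethyl(phenyl)silyl ether of 7 | C1CC[C@]2(O[Si](C)(C)c3ccccc3)[C@@](C)(C(=O)OCC)CCC[C@]2(C)C1=O | intermediate (not isolated)
7 | ethyl 5β-hydroxy-4α,10β-dimethyl-9-oxodecalin-4β-carboxylate | C1CC[C@]2(O)[C@@](C)(C(=O)OCC)CCC[C@]2(C)C1=O | intermediate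
8 | ethyl 4α,10β-dimethyl-9-oxodecal-5-ene-4β-carboxylate | C1CC=C2[C@@](C)(C(=O)OCC)CCC[C@]2(C)C1=O | intermediate
9 | ethyl 4α,10β-dimethyl-9-oxo-5α-decalin-4β-carboxylate | C1CC[C@H]2[C@@](C)(C(=O)OCC)CCC[C@]2(C)C1=O | intermediate
10 | ethyl 4α,8,10β-trimethyl-9-oxo-5α-decalin-4β-carboxylate (C8 epimers) | CC1CC[C@H]2[C@@](C)(C(=O)OCC)CCC[C@]2(C)C1=O | intermediate
11 | ethyl 4α,8,10β-trimethyl-9-oxo-5α-decal-7-ene-4β-carboxylate | CC1=CC[C@H]2[C@@](C)(C(=O)OCC)CCC[C@]2(C)C1=O | intermediate
12 | 3-bromofuran | Brc1ccoc1 | starting material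
13 | oxirane | C1CO1 | starting material
14 | furan-3-yllithium | [Li]c1ccoc1 | intermediate (not isolated)
15 | 2-(furan-3-yl)ethan-1-ol | OCCc1ccoc1 | intermediate
16 | 3-(2-iodoethyl)furan | ICCc1ccoc1 | intermediate
17 | [2-(furan-3-yl)ethyl]lithium | [Li]CCc1ccoc1 | intermediate (not isolated)
18 | ethyl 15,16-epoxy-9-hydroxylabda-7,13(16),14-trien-19-oate (C9 epimers) | CC1=CC[C@H]2[C@@](C)(C(=O)OCC)CCC[C@]2(C)C1(O)CCc1ccoc1 | intermediate
19 | ethyl 15,16-epoxy-7-oxolabda-8,13(16),14-trien-19-oate | CC=1C(=O)C[C@H]2[C@@](C)(C(=O)OCC)CCC[C@]2(C)C=1CCc1ccoc1 | intermediate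
20 | 15,16-epoxylabda-8,13(16),14-triene-7β,19-diol | CC=1[C@@H](O)C[C@H]2[C@@](C)(CO)CCC[C@]2(C)C=1CCc1ccoc1 | intermediate
21 | 19-(tert-butyldimethylsilyloxy)-15,16-epoxylabda-8,13(16),14-trien-7β-ol | CC=1[C@@H](O)C[C@H]2[C@@](C)(CO[Si](C)(C)C(C)(C)C)CCC[C@]2(C)C=1CCc1ccoc1 | intermediate (not isolated)
22 | 7β-acetoxy-19-(tert-butyldimethylsilyloxy)-15,16-epoxylabda-8,13(16),14-triene | CC=1[C@@H](OC(C)=O)C[C@H]2[C@@](C)(CO[Si](C)(C)C(C)(C)C)CCC[C@]2(C)C=1CCc1ccoc1 | intermediate
23 | 7β-acetoxy-19-(tert-butyldimethylsilyloxy)-8α,9α:15,16-diepoxylabda-13(16),14-diene | C[C@@]13[C@@H](OC(C)=O)C[C@H]2[C@@](C)(CO[Si](C)(C)C(C)(C)C)CCC[C@]2(C)[C@@]1(O3)CCc1ccoc1 | intermediate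
24 | 7β,8β-(2-methyl-1,3-dioxolan-2-ylium) ion of the 16-(phenylselanyl) spiro-ether, triflate salt (C16 epimers) | CC(=[O+]3)O[C@@]1(C)[C@@H]3C[C@H]2[C@@](C)(CO[Si](C)(C)C(C)(C)C)CCC[C@]2(C)[C@@]12CC[C@]1(C=COC1[Se]c1ccccc1)O2.[O-]S(=O)(=O)C(F)(F)F | intermediate (not isolated)
25 | 8β-acetoxy-19-(tert-butyldimethylsilyloxy)-9α,13R:15,16-diepoxy-16-(phenylselanyl)labd-14-en-7β-ol (C16 epimers) | CC(=O)O[C@@]1(C)[C@@H](O)C[C@H]2[C@@](C)(CO[Si](C)(C)C(C)(C)C)CCC[C@]2(C)[C@@]12CC[C@]1(C=COC1[Se]c1ccccc1)O2 | intermediate
26 | 8β-acetoxy-19-(tert-butyldimethylsilyloxy)-9α,13R:15,16-diepoxylabd-14-en-7β-ol | CC(=O)O[C@@]1(C)[C@@H](O)C[C@H]2[C@@](C)(CO[Si](C)(C)C(C)(C)C)CCC[C@]2(C)[C@@]12CC[C@]1(C=COC1)O2 | intermediate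
27 | 8β-acetoxy-19-(tert-butyldimethylsilyloxy)-9α,13R:15,16-diepoxylabd-14-en-7-one | CC(=O)O[C@@]1(C)C(=O)C[C@H]2[C@@](C)(CO[Si](C)(C)C(C)(C)C)CCC[C@]2(C)[C@@]12CC[C@]1(C=COC1)O2 | intermediate
28 | 8β-acetoxy-9α,13R:15,16-diepoxy-19-hydroxylabd-14-en-7-one | CC(=O)O[C@@]1(C)C(=O)C[C@H]2[C@@](C)(CO)CCC[C@]2(C)[C@@]12CC[C@]1(C=COC1)O2 | target

**Step count and risks**

Total steps: 18. Longest linear sequence: 16 (steps 1–7 and 10–18); steps 8–9 make the side chain.

Most likely to fail, 1: step 3. The aldol must join a tetrasubstituted enolate carbon to a ketone next to a quaternary carbon, so plain conjugate reduction without ring closure, or low ee, is possible. The fallback sets out from 3 and comes back at 8, making the C4 quaternary centre by alkylation instead of in the aldol. Olefination of 3 with ethyl (triphenylphosphoranylidene)acetate gives ethyl (2E)-5-(1-methyl-2,6-dioxocyclohexyl)pent-2-enoate F1. The same copper hydride reductive aldol, now on the α-unsubstituted enoate type for which it is established, gives ethyl 5β-[dimethyl(phenyl)silyloxy]-10β-methyl-9-oxodecalin-4β-carboxylate F2 and after acid work-up ethyl 5β-hydroxy-10β-methyl-9-oxodecalin-4β-carboxylate F3, in which only C10 has to be right. Burgess dehydration gives ethyl 10β-methyl-9-oxodecal-5-ene-4-carboxylate F4. LDA (2.2 equiv) then MeI (1.0 equiv) methylates the more basic ester dienolate at C4 from the α-face, anti to the C10 methyl, which gives 8.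

Most likely to fail, 2: step 12. The acetate relay in step 15 needs the 7β-alcohol, and hydride delivery from the β-face would give the 7α-epimer. The fallback sets out from 19 and comes back at 22, setting C7 by inversion instead of by hydride face selection. The reduction product 15,16-epoxylabda-8,13(16),14-triene-7α,19-diol F5 is silylated at O19 to 19-(tert-butyldimethylsilyloxy)-15,16-epoxylabda-8,13(16),14-trien-7α-ol F6. A Mitsunobu reaction with acetic acid (PPh3, DIAD) then inverts C7 and gives 22.

Most likely to fail, 3: step 15. Possible failures are substitution at C16 instead of addition, a second selenenylation of the enol ether that is formed, capture of the regioisomeric furanium ion, and poor C13 selectivity. The fallback sets out from 23 and comes back at 25, separating the two events. The epoxide is first opened in the classical way (BF3·OEt2 cat., then water, with acetate participation) to 8β-acetoxy-19-(tert-butyldimethylsilyloxy)-15,16-epoxylabda-13(16),14-diene-7β,9α-diol F7. Its free, more nucleophilic tertiary 9α-hydroxyl is then cyclised onto the furan with N-(phenylseleno)phthalimide and catalytic CSA to give 25. C13 epimers, if formed, are separated at 25.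

**Further compounds**

F1 | step 3 | ethyl (2E)-5-(1-methyl-2,6-dioxocyclohexyl)pent-2-enoate | CCOC(=O)/C=C/CCC1(C)C(=O)CCCC1=O
F2 | step 3 | ethyl 5β-[dimethyl(phenyl)silyloxy]-10β-methyl-9-oxodecalin-4β-carboxylate | C1CC[C@]2(O[Si](C)(C)c3ccccc3)[C@@H](C(=O)OCC)CCC[C@]2(C)C1=O
F3 | step 3 | ethyl 5β-hydroxy-10β-methyl-9-oxodecalin-4β-carboxylate | C1CC[C@]2(O)[C@@H](C(=O)OCC)CCC[C@]2(C)C1=O
F4 | step 3 | ethyl 10β-methyl-9-oxodecal-5-ene-4-carboxylate | C1CC=C2[C@@H](C(=O)OCC)CCC[C@]2(C)C1=O
F5 | step 12 | 15,16-epoxylabda-8,13(16),14-triene-7α,19-diol | CC=1[C@H](O)C[C@H]2[C@@](C)(CO)CCC[C@]2(C)C=1CCc1ccoc1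
F6 | step 12 | 19-(tert-butyldimethylsilyloxy)-15,16-epoxylabda-8,13(16),14-trien-7α-ol | CC=1[C@H](O)C[C@H]2[C@@](C)(CO[Si](C)(C)C(C)(C)C)CCC[C@]2(C)C=1CCc1ccoc1
F7 | step 15 | 8β-acetoxy-19-(tert-butyldimethylsilyloxy)-15,16-epoxylabda-13(16),14-diene-7β,9α-diol | CC(=O)O[C@@]1(C)[C@@H](O)C[C@H]2[C@@](C)(CO[Si](C)(C)C(C)(C)C)CCC[C@]2(C)[C@@]1(O)CCc1ccoc1
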